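## Structural features

CNP0525404.1 is a linear A–B–C–D tetracycle: a 5,6-dimethyl-2-pyranone (ring A) is fused through its C3–C4 bond to a dihydropyran (ring B), ring B shares the hemiketal carbon and the neighbouring methine with a cycloheptanone (ring C), and ring C shares its tertiary carbinol carbon and an sp2 carbon with a 5,5-dimethylcyclopent-2-enone (ring D). Going round ring C the atoms are called Ca (hemiketal carbon, bonded to the ring A oxygen), Cb (CH–OH), Cc (C=O), Cd (C–OH), Ce (enone β-carbon), Cf (CH–CH3) and Cg (CH carrying the methylene Ck of ring B); ring D is completed by Ch (=CH), Ci (C=O) and Cj (CMe2). All five stereocentres lie on ring C: Cg (R), Ca (S) and Cb (R) are contiguous, Cf (R) adjoins Cg, and Cd (R) stands alone between Cc, Cj and Ce. The hemiketal is the closed tautomer of a 2-hydroxy-1,3-diketone, the Cd–Cc unit is a tertiary α-ketol open to acyloin shift, and the 4-oxy-2-pyranone is a vinylogous ester that does not tolerate strong nucleophiles; Ca, Cb and Cg can epimerise by ring opening and enolisation. The real difficulty is the seven-membered ring together with Cd, a fully substituted carbinol carbon with no hydrogen on any neighbour, which must therefore be set irreversibly and in the absolute sense. The key step uses the array Cd–Cc(=O)–Cb–Ca: Cc with its two neighbours is a 2-oxyallyl unit whose termini Cd and Cb are bonded to Ce and Ca, the 5- and 2-carbons of a former 2-methoxyfuran whose methoxy-bearing carbon is Ca and whose ring oxygen, once expelled from Ce, leaves the ring D enone.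

## Logic of the disconnections

20 ⇒ 19. Cut: the O–Ca bond of ring B and, as protecting groups, the O–H bonds at Cb, Cd and on ring A. Reason: the hemiketal is only the closed tautomer of a 2-oxy-1,3-diketone, so 19 already holds every carbon and oxygen of 20. Gain: ring B and the configurations at Ca, Cb and Cg need not be built. Demand: the last step must remove two silyl ethers and one acetal, close ring B and let Ca, Cb and Cg equilibrate while Cd and Cf stay untouched.

19 ⇒ 17 (through 18). Cut: the Cb–O bond. Reason: Cb is the only carbon between two carbonyl groups and so the only strongly nucleophilic carbon of 17. Gain: a CH2 group without a stereocentre. Demand: one electrophilic oxygen transfer to the enol derivative 18 that leaves the ring D enone, ring A and the methine Cg alone.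

17 ⇒ 16. In the reverse sense Ce and Ca are tied together again: the Ce–O bond of an oxygen bridge and the Ca–OCH3 bond are restored. Reason: a β-alkoxy ketone is a masked enone and a methyl ketal a masked ketone. Gain: 16 is an oxygen-bridged bicycle, the imprint of a furan. Demand: the forward elimination must start from the ring D ketone enolate so that the C–O bond at Ce, not that at Ca, breaks.

16 ⇒ 15. Cut: the C–H bonds at Cf and Cg. Reason: a tetrasubstituted Cf=Cg alkene is what a furan leaves behind. Gain: two stereocentres fewer. Demand: hydrogen must reach the hindered alkene from the face of the oxygen bridge, which gives Cf as in 20. The same syn addition gives Cg in the wrong sense, so Cg has to be inverted later, in 19 → 20, where it is α to a ketone.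

15 ⇒ 14. Cut: Cd–Ce and Cb–Ca, the two bonds that the three-carbon unit Cd–Cc–Cb forms across positions 5 and 2 of a furan. Reason: this is the one cut that removes both carbocycles and the non-epimerisable Cd at once. Gain: 15 with three stereocentres becomes the achiral 14. The two are isomers (C30H44O9Si), the descriptors of 15 describe the only relative arrangement the tether allows, and Cd of 15 has the spatial arrangement of Cd in 20. Demand: a chiral Lewis acid must select one face of the Cd ketone, the furan must attack Cd and not Cb, and the second bond must form before the intermediate cation decays.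

14 ⇒ 13. Cut: the O–CH3 bond of the methoxyfuran. Reason: a 2-methoxyfuran is the O-methyl ether of the aromatic enolate of a butenolide. Gain: a stable lactone replaces an acid-sensitive furan. Demand: removal of the single proton at C5 of the lactone and O- rather than C-methylation, with the side-chain ketones present.

13 ⇒ 8 + 12. Cut: the Ce–Ch bond. Reason: Ce is the acetal-level carbon of a γ-alkoxybutenolide and Ch the terminus of a silyl enol ether, a natural electrophile–nucleophile pair. Gain: the side chain arrives with its 2-silyloxy enone complete, so no regioselective enolisation is needed late. Demand: of the two enol ether termini of 12 only the electron-rich one may react.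

8 ⇒ 6 + 4 (through 7). Cut: the Cg–Ck bond. Reason: Cg is the α-carbon of a butenolide dienolate and Ck a benzylic-type halide carbon. Gain: ring A and the furanone become two simple heterocycles. Demand: α-alkylation of the dienolate rather than γ- or O-alkylation.

4 ⇒ 3 ⇒ 2 ⇒ 1, and 6 ⇒ 5. Cuts: C–Br, then the bond from ring A carbon 3 to Ck, then the acetal O–C bond; for 6 the O–CH3 bond. Reason: 1 and 5 are commercial and carry all ring atoms. Gain: one-carbon and protecting-group operations only. Demand: metalation of 2 at the ring position between its two oxygen functions and not at a methyl group.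

12 ⇒ 11 ⇒ 10 ⇒ 9. Cuts: two O–Si bonds, the carbonyl oxygen at the future Cc, and two C–CH3 bonds at the future Cj. Reason: 11 has only two enolisable positions, both terminal methyl groups, so its double enol ether forms without a regiochemical choice. Gain: a commercial 1,3-diketone. Demand: oxidation of the methylene of the ethyl ketone in 10 in preference to its methyl ketone.

## Other disconnections considered

Alternative 1: The cut is the Cc–Cd bond. In the forward direction a chiral triazolylidene carbene would turn the aldehyde carbon (future Cc) of the ring-B-closed aldehyde–dione A1 into an acyl anion equivalent that attacks the nearer ketone of its 2,2-dimethylcyclopentane-1,3-dione. This crossed aldehyde–ketone benzoin would close ring C and give the acyloin A2, in which ring D is still saturated.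
- In its favour: the reaction class is established, including enantioselective closures onto one carbonyl of a cyclic 1,3-diketone. It creates the tertiary α-ketol directly, with the oxygen at Cb and ring B already present, so neither a late oxygenation at Cb nor a hydrogenation is needed. On precedent and on these two redox operations it is the better plan.
- Against it: A1 must already hold ring B as a mixed ketal and the stereocentres Ca, Cb, Cf and Cg, assembled stereoselectively beforehand. The catalyst would have to match or override that substrate bias. Seven-membered benzoin closures are less favourable than five- or six-membered ones. The α-silyloxy aldehyde next to a ketal carbon is hindered and can epimerise under the basic conditions. A2 still needs a dehydrogenation of ring D (Ce–Ch).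
- Comparison: structurally it front-loads the stereochemistry, whereas 14 is flat. Mechanistically it is the safer single step. In step economy it forms one ring and one C–C bond where step 11 forms two of each. The two plans are equal in relying on a chiral catalyst for Cd.

Alternative 2: The cuts are the O–Ca bond of ring B and the Ca–Cb bond. Forward, LiN(SiMe3)2 would deprotonate the ring A hydroxyl and the silyloxymethyl ketone of the hydroxy ester A3. The ring A oxygen would acylate itself with the methyl ester, and the enolate carbon Cb would add to the resulting enol lactone carbonyl. The tetrahedral adduct is the hemiketal itself, so the product would be A4, the bis-silyl ether of 20.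
- In its favour: Ca appears directly at the hemiketal level with the oxygen at Cb in place, rings B and C close in one operation, and A4 is one deprotection from 20. In the length and mildness of the endgame it is better than the chosen plan, which needs steps 12 to 15.
- Against it: A3 presupposes ring D with the tertiary silyl ether at Cd and the centres Cf and Cg, so the hardest centre is only moved upstream. The enolate of an α-silyloxy ketone can undergo silyl migration. Cg is α to the ester and mobile under the base. The seven-membered closure onto a reversibly formed lactone competes with retro-lactonisation and intermolecular acylation.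
- Comparison: both plans end in an equilibrating hemiketal (equal). The alternative uses only known reaction types (better) but offers no answer for Cd, which step 11 sets catalytically from an achiral compound. Counted from commercial materials it would be expected to be the longer route.

Alternative 3: The cut is the Ca–Cb bond, made by ring contraction. Forward, base and PPh3 would induce an Eschenmoser sulfide contraction of the eight-membered thialactone A5: the α-thio ketone carbon Cb attacks the thioester carbonyl Ca, the episulfide gives up sulfur to the phosphine, and the seven-membered 1,3-diketone A6 results.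
- In its favour: it is a named, known route to 1,3-dicarbonyl units and replaces a direct seven-membered C–C closure by C–S bond formation followed by contraction. A6 is the Cg epimer of 17 with the configuration of the target already in place, so it could enter the chosen endgame at step 14 without a later epimerisation. On that point it is better; on the late oxygenation at Cb the two plans are equal.
- Against it: A5 again requires Cd, Cf and Cg beforehand. The eight-membered thiolactone is an unfavourable medium ring. Sulfide contraction is most reliable with thioamides or doubly activated partners and would be slow for a simple thioester and a ketone flanked by the fully substituted Cd. Sulfur and phosphine residues burden a late intermediate.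
- Comparison: structurally it makes one bond of ring C and no stereocentre. Mechanistically it is precedented where step 11 is not. In step economy it is clearly longer, because everything step 11 creates must be made separately.

Key step: step 11

Remark on the chemistry: Ar stands for 4-(methoxymethoxy)-5,6-dimethyl-2-oxo-2H-pyran-3-yl (protected ring A); atom labels Ca to Ck are those defined under "Structural features".
Assumption: with Cd and Cf fixed, the arrangement of 20 at the exchangeable centres Ca, Cb and Cg (trans-fused rings B and C) is taken to be the thermodynamically preferred one; compounds 5 to 8 and 13, racemic at a centre that is erased later, are written without a stereodescriptor.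

Step 1
Reactants: 1 4-hydroxy-5,6-dimethyl-2H-pyran-2-one
Product: 2 4-(methoxymethoxy)-5,6-dimethyl-2H-pyran-2-one
Conditions: MOMCl, i-Pr2NEt, CH2Cl2, 0 °C → rt
Reagents that add atoms: chloromethyl methyl ether, COCCl
Why: O-Alkylation of the vinylogous carboxylic acid with a hard α-chloro ether (Williamson-type ether synthesis) should give the 4-alkoxy-2-pyranone. The acetal masks the acidic hydroxyl group through the base and Lewis acid steps and is shed by aqueous acid at the end.

Step 2
Reactants: 2 4-(methoxymethoxy)-5,6-dimethyl-2H-pyran-2-one
Product: 3 3-(hydroxymethyl)-4-(methoxymethoxy)-5,6-dimethyl-2H-pyran-2-one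
Conditions: n-BuLi, THF, −78 °C, 20 min; (CH2O)n, −78 °C → rt; H2O
Reagents that add atoms: formaldehyde (as paraformaldehyde), C=O
Why: Directed ring lithiation: the proton at C3 lies between the lactone carbonyl and the acetal oxygen, which both bind lithium, so short exposure to n-BuLi at −78 °C should metalate there and not at the 6-methyl group. The lithio species adds to formaldehyde and gives the primary alcohol that becomes Ck.

Step 3
Reactants: 3 3-(hydroxymethyl)-4-(methoxymethoxy)-5,6-dimethyl-2H-pyran-2-one
Product: 4 3-(bromomethyl)-4-(methoxymethoxy)-5,6-dimethyl-2H-pyran-2-one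
Conditions: CBr4, PPh3, CH2Cl2, 0 °C
Reagents that add atoms: tetrabromomethane, BrC(Br)(Br)Br
Why: Appel reaction: the neutral phosphonium-mediated exchange of the primary hydroxyl for bromide avoids acid that would cleave the acetal. The product is an activated benzylic-type alkylating agent and is used without delay.

Step 4
Reactants: 5 5-hydroxy-4-methylfuran-2(5H)-one (racemic)
Product: 6 5-methoxy-4-methylfuran-2(5H)-one (racemic)
Conditions: MeOH, p-TsOH (cat.), reflux
Reagents that add atoms: methanol, CO
Why: Acid-catalysed exchange of the lactol hydroxyl for methoxyl (pseudo-ester formation) turns the commercial hydroxybutenolide into a base-stable mixed acetal. The methoxy group later serves as the leaving group at the future Ce.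

Step 5
Reactants: 6 5-methoxy-4-methylfuran-2(5H)-one (racemic); 4 3-(bromomethyl)-4-(methoxymethoxy)-5,6-dimethyl-2H-pyran-2-one
Product: 8 3-(ArCH2)-5-methoxy-4-methylfuran-2(5H)-one (racemic), via 2(3H)-furanone tautomer 7 (not isolated)
Conditions: LiN(i-Pr)2, THF, −78 °C; 4, −78 → −30 °C; then Et3N, rt
Reagents that add atoms: none
Why: Deprotonation at C5 gives the aromatic 5-methoxy-2-oxidofuran, and as a lithium dienolate it should be alkylated by the reactive bromide at the α-carbon C3 (dienolate α-alkylation), which forms the Cg–Ck bond. Triethylamine then moves the double bond of 7 back into conjugation with the lactone carbonyl; the centre at C5 is racemic and is erased in step 10.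

Step 6
Reactants: 9 hexane-2,4-dione
Product: 10 3,3-dimethylhexane-2,4-dione
Conditions: MeI (3 equiv), K2CO3, acetone, reflux
Reagents that add atoms: iodomethane, CI
Why: Twofold C-methylation of the 1,3-diketone at its central carbon (enolate alkylation) installs the gem-dimethyl carbon Cj. After the first methylation the one remaining proton between the carbonyl groups is replaced in the same way.

Step 7
Reactants: 10 3,3-dimethylhexane-2,4-dione
Product: 11 3,3-dimethylhexane-2,4,5-trione
Conditions: SeO2, 1,4-dioxane, H2O (trace), 90 °C
Reagents that add atoms: selenium dioxide, O=[Se]=O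
Why: Riley oxidation: selenium dioxide oxidises the α-methylene group of the ethyl ketone, which enolises more readily than the methyl group of the other ketone, to a carbonyl group and so gives the vicinal diketone. The quaternary carbon rules out any oxidation between the two original carbonyl groups.

Step 8
Reactants: 11 3,3-dimethylhexane-2,4,5-trione
Product: 12 3,3-dimethyl-2,5-bis(triethylsilyloxy)hexa-1,5-dien-4-one
Conditions: Et3SiOTf (2.3 equiv), Et3N, CH2Cl2, −78 → 0 °C
Reagents that add atoms: triethylsilyl trifluoromethanesulfonate, CC[Si](CC)(CC)OS(=O)(=O)C(F)(F)F
Why: Soft enolisation: the two methyl groups are the only enolisable positions, so silyl triflate and amine should give the bis(silyl enol ether) without any regiochemical choice. One terminus is then a nucleophilic silyl enol ether and the other the 2-silyloxy enone of the key step, which removes the need for a selective enolisation late in the route.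

Step 9
Reactants: 8 3-(ArCH2)-5-methoxy-4-methylfuran-2(5H)-one (racemic); 12 3,3-dimethyl-2,5-bis(triethylsilyloxy)hexa-1,5-dien-4-one
Product: 13 3-(ArCH2)-5-[3,3-dimethyl-2,4-dioxo-5-(triethylsilyloxy)hex-5-en-1-yl]-4-methylfuran-2(5H)-one (racemic)
Conditions: Me3SiOTf (10 mol %), CH2Cl2, −78 °C; Et3N
Reagents that add atoms: none
Why: Mukaiyama-type substitution: the silyl triflate ionises the lactol methyl ether to an oxygen-stabilised allylic cation at C5, which is captured by the electron-rich 1,1-disubstituted silyl enol ether of 12 and forms the Ce–Ch bond. The cross-conjugated 2-silyloxy enone terminus is far less nucleophilic and should survive; C4 is fully substituted, so conjugate addition does not compete.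

Step 10
Reactants: 13 3-(ArCH2)-5-[3,3-dimethyl-2,4-dioxo-5-(triethylsilyloxy)hex-5-en-1-yl]-4-methylfuran-2(5H)-one (racemic)
Product: 14 1-[4-(ArCH2)-5-methoxy-3-methylfuran-2-yl]-3,3-dimethyl-5-(triethylsilyloxy)hex-5-ene-2,4-dione (achiral)
Conditions: KN(SiMe3)2, THF, −78 °C, 5 min; MeOTf, −78 °C; pH 7 buffer
Reagents that add atoms: methyl trifluoromethanesulfonate, COS(=O)(=O)C(F)(F)F
Why: The proton at C5 is the most acidic in 13 because its removal gives an aromatic 2-oxidofuran, and the hard electrophile methyl triflate should alkylate this fully substituted potassium dienolate on oxygen (enolate O-alkylation) to give the 2-methoxyfuran. Deprotonation and trapping within minutes at −78 °C are meant to outrun addition of the anion to the side-chain ketones and elimination from a side-chain enolate.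

Step 11
Reactants: 14 1-[4-(ArCH2)-5-methoxy-3-methylfuran-2-yl]-3,3-dimethyl-5-(triethylsilyloxy)hex-5-ene-2,4-dione (achiral)
Product: 15 oxygen-bridged (4+3) cycloadduct (O bridge Ca–Ce; CH3O at Ca; Et3SiO at Cd; Cf(CH3)=Cg(CH2Ar); ring D cyclopentanone; Ca S, Cd S, Ce S)
Conditions: Cu(OTf)2 (20 mol %), tBu-box (22 mol %, using the enantiomer that gives the drawn configuration), 4 Å MS, CH2Cl2, −40 °C
Reagents that add atoms: none
Why: Proposed new method: Cu(OTf)2 and the bis(oxazoline) 2,2′-isopropylidenebis(4-tert-butyl-2-oxazoline) should bind the two ketone oxygens of the 2,2-dimethyl-1,3-dione as a six-membered chelate, so that the Cd carbonyl with its silyloxyvinyl substituent acts as a 2-oxyallyl cation equivalent. The furan carbon Ce (position 5, the most nucleophilic) adds to Cd in a five-membered (5-exo) closure that forms ring D and leaves a methoxy-stabilised oxocarbenium ion at Ca. The silyl enol ether carbon Cb then adds to Ca on the same face, closing the seven-membered ring C across the furan (net (4+3), the furan oxygen becoming the Ca–Ce bridge), and the triethylsilyl group passes from the new oxocarbenium oxygen to the copper alkoxide at Cd, which frees the catalyst. The closest known reactions are Lewis-acid-catalysed (4+3) cycloadditions of 2-silyloxy enals with furans and intramolecular furan–oxyallyl cation cycloadditions; new here are a ketone terminus that reacts first, a 2-methoxyfuran and chelate-based enantiocontrol. Cd is set by the chiral ligand, which differentiates the two faces of the chelated ketone; the ligand enantiomer is chosen to deliver 15 with Cd (S). Ce follows from Cd because the three-atom tether allows only a cis-fused five-membered ring, and Ca follows from Ce because the oxygen bridge can span only one face. The step needs 1,2-addition at Cd in preference to conjugate addition at Cb, which the five- versus seven-membered first closure secures, and it needs the catalysed path to outrun any background cyclisation, for which low temperature and the absence of other Lewis acids are relied on.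

Step 12
Reactants: 15 oxygen-bridged (4+3) cycloadduct (O bridge Ca–Ce; CH3O at Ca; Et3SiO at Cd; Cf(CH3)=Cg(CH2Ar); ring D cyclopentanone; Ca S, Cd S, Ce S)
Product: 16 dihydro cycloadduct (as 15 but CH–CH3 at Cf and CH–CH2Ar at Cg, both hydrogens on the face of the O bridge; Ca S, Cd S, Ce S, Cf R, Cg S)
Conditions: H2 (50 bar), [Ir(cod)(PCy3)(py)][B(3,5-(CF3)2C6H3)4] (5 mol %), CH2Cl2, rt
Reagents that add atoms: none
Why: Catalytic hydrogenation with a cationic iridium catalyst suited to tetrasubstituted alkenes: both hydrogens should be delivered to the exo face of the strained bridged alkene, the face of the oxygen bridge, because the endo face is shielded by the three-carbon ketone bridge. This sets Cf (R) as in the target and Cg (S), the epimer of the target, which is corrected in step 15; ketones, the pyranone and the acetal should not be touched.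

Step 13
Reactants: 16 dihydro cycloadduct (Ca S, Cd S, Ce S, Cf R, Cg S)
Product: 17 ring C 1,3-diketone (Ca=O, Cc=O) fused to the ring D cyclopentenone (Et3SiO at Cd; CH3 at Cf; CH2Ar at Cg; Cd R, Cf R, Cg S)
Conditions: DBU, toluene, 0 °C → rt; aq. NH4Cl
Reagents that add atoms: none
Why: E1cB elimination (retro-oxa-Michael): the enolate of the ring D ketone expels the bridging oxygen from Ce, whose C–O bond is aligned with the enolate π system, and the released hemiketal alkoxide at Ca collapses to the ketone with loss of methanol. This gives the cyclopentenone and the ring C 1,3-diketone in one operation; no stereocentre is touched, the descriptor at Cd changing from S to R only because the priorities of its neighbours change.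

Step 14
Reactants: 17 ring C 1,3-diketone fused to the ring D cyclopentenone (Cd R, Cf R, Cg S)
Product: 19 2-(triethylsilyloxy)-1,3-diketone of ring C (Et3SiO at Cb/Cd; Cb S; Cd R; Cf R; Cg S), via enol triethylsilyl ether 18 (not isolated)
Conditions: Et3SiOTf, Et3N, CH2Cl2, −78 °C; then DMDO, acetone, −78 → −40 °C
Reagents that add atoms: triethylsilyl trifluoromethanesulfonate, CC[Si](CC)(CC)OS(=O)(=O)C(F)(F)F; dimethyldioxirane, CC1(C)OO1
Why: Rubottom oxidation: O-silylation of the enolised 1,3-diketone gives 18, whose electron-rich Ca=Cb double bond should be epoxidised by the neutral dioxirane in preference to the enone and the pyranone, and silyl migration opens the epoxide to the 2-silyloxy-1,3-diketone. The silyl ether and one equivalent of oxidant at low temperature are meant to stop the reaction at mono-oxygenation; Cb lies between two carbonyl groups, is configurationally labile and is drawn in the arrangement that maps onto the target.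

Step 15
Reactants: 19 2-(triethylsilyloxy)-1,3-diketone of ring C (Cb S; Cd R; Cf R; Cg S)
Product: 20 CNP0525404.1 (Ca S, Cb R, Cd R, Cf R, Cg R)
Conditions: 2 M HCl, THF, 0 → 40 °C
Reagents that add atoms: none
Why: Aqueous acid hydrolyses both silyl ethers and the methoxymethyl ether, and the freed ring A hydroxyl adds to the Ca ketone to close ring B as the hemiketal. Under the same conditions Cg and Cb epimerise through the enol of the open-chain ketone and Ca through ring opening, so these three centres should settle, relative to the fixed Cd and Cf, in the trans-fused arrangement of the target.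

## Compound list

(Ar = 4-(methoxymethoxy)-5,6-dimethyl-2-oxo-2H-pyran-3-yl)

1 | 4-hydroxy-5,6-dimethyl-2H-pyran-2-one | Cc1oc(=O)cc(O)c1C | starting material
2 | 4-(methoxymethoxy)-5,6-dimethyl-2H-pyran-2-one | COCOc1cc(=O)oc(C)c1C | intermediate
3 | 3-(hydroxymethyl)-4-(methoxymethoxy)-5,6-dimethyl-2H-pyran-2-one | COCOc1c(CO)c(=O)oc(C)c1C | intermediate
4 | 3-(bromomethyl)-4-(methoxymethoxy)-5,6-dimethyl-2H-pyran-2-one | COCOc1c(CBr)c(=O)oc(C)c1C | intermediate
5 | 5-hydroxy-4-methylfuran-2(5H)-one (racemic) | CC1=CC(=O)OC1O | starting material
6 | 5-methoxy-4-methylfuran-2(5H)-one (racemic) | COC1OC(=O)C=C1C | intermediate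
7 | 3-(ArCH2)-5-methoxy-4-methylfuran-2(3H)-one (racemic) | COC1=C(C)C(Cc2c(OCOC)c(C)c(C)oc2=O)C(=O)O1 | intermediate (not isolated)
8 | 3-(ArCH2)-5-methoxy-4-methylfuran-2(5H)-one (racemic) | COC1OC(=O)C(Cc2c(OCOC)c(C)c(C)oc2=O)=C1C | intermediate
9 | hexane-2,4-dione | CCC(=O)CC(C)=O | starting material
10 | 3,3-dimethylhexane-2,4-dione | CCC(=O)C(C)(C)C(C)=O | intermediate
11 | 3,3-dimethylhexane-2,4,5-trione | CC(=O)C(=O)C(C)(C)C(C)=O | intermediate
12 | 3,3-dimethyl-2,5-bis(triethylsilyloxy)hexa-1,5-dien-4-one | C=C(O[Si](CC)(CC)CC)C(=O)C(C)(C)C(=C)O[Si](CC)(CC)CC | intermediate
13 | 3-(ArCH2)-5-[3,3-dimethyl-2,4-dioxo-5-(triethylsilyloxy)hex-5-en-1-yl]-4-methylfuran-2(5H)-one (racemic) | C=C(O[Si](CC)(CC)CC)C(=O)C(C)(C)C(=O)CC1OC(=O)C(Cc2c(OCOC)c(C)c(C)oc2=O)=C1C | intermediate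
14 | 1-[4-(ArCH2)-5-methoxy-3-methylfuran-2-yl]-3,3-dimethyl-5-(triethylsilyloxy)hex-5-ene-2,4-dione (achiral; key-step precursor) | C=C(O[Si](CC)(CC)CC)C(=O)C(C)(C)C(=O)Cc1oc(OC)c(Cc2c(OCOC)c(C)c(C)oc2=O)c1C | intermediate
15 | oxygen-bridged (4+3) cycloadduct: ring C bridged by O from Ca to Ce and cis-fused at Cd–Ce to cyclopentanone ring D; CH3O at Ca, Et3SiO at Cd on the face of the bridge, Cf(CH3)=Cg(CH2Ar); Ca S, Cd S, Ce S | COCOc1c(C)c(C)oc(=O)c1CC1=C(C)[C@@]2(O3)CC(=O)C(C)(C)[C@@]2(O[Si](CC)(CC)CC)C(=O)C[C@@]13OC | intermediate
16 | dihydro cycloadduct: as 15 with H at Cf and Cg on the face of the O bridge; Ca S, Cd S, Ce S, Cf R, Cg S | COCOc1c(C)c(C)oc(=O)c1C[C@H]1[C@@H](C)[C@@]2(O3)CC(=O)C(C)(C)[C@@]2(O[Si](CC)(CC)CC)C(=O)C[C@@]13OC | intermediate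
17 | ring C 1,3-diketone (Ca=O, Cc=O) fused to the ring D cyclopentenone; Et3SiO at Cd, CH3 at Cf, CH2Ar at Cg; Cd R, Cf R, Cg S | O=C1CC(=O)[C@@]2(O[Si](CC)(CC)CC)C(=CC(=O)C2(C)C)[C@H](C)[C@@H]1Cc1c(OCOC)c(C)c(C)oc1=O | intermediate
18 | enol triethylsilyl ether of 17 (Et3SiO at Ca, Ca=Cb); Cd R, Cf R, Cg S | CC[Si](CC)(CC)OC1=CC(=O)[C@@]2(O[Si](CC)(CC)CC)C(=CC(=O)C2(C)C)[C@H](C)[C@@H]1Cc1c(OCOC)c(C)c(C)oc1=O | intermediate (not isolated)
19 | 2-(triethylsilyloxy)-1,3-diketone of ring C: Et3SiO at Cb and at Cd; Cb S (labile), Cd R, Cf R, Cg S | O=C1[C@H](O[Si](CC)(CC)CC)C(=O)[C@@]2(O[Si](CC)(CC)CC)C(=CC(=O)C2(C)C)[C@H](C)[C@@H]1Cc1c(OCOC)c(C)c(C)oc1=O | intermediate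
20 | CNP0525404.1; Ca S, Cb R, Cd R, Cf R, Cg R | Cc1oc(=O)c2c(c1C)O[C@]1(O)[C@H](O)C(=O)[C@@]3(O)C(=CC(=O)C3(C)C)[C@H](C)[C@H]1C2 | target

## Step count and least certain steps

Total step count: 15. Longest linear sequence: 11 steps (1, 2, 3, 5, 9, 10, 11, 12, 13, 14, 15); steps 4 and 6 to 8 prepare the two partner fragments.

Step 11 (proposed new method). Most likely failures:
- The second ring closure may not follow the first, and the oxocarbenium ion may then lose its methyl group to give a spiro-lactone.
- Enantiofacial discrimination may be poor if the 1,3-dione chelate is loose or an uncatalysed cyclisation competes.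
- The Lewis acid may open the product ketal or remove the acetal on ring A.

Step 12. Most likely failures: no turnover at an alkene flanked by two fully substituted bridgeheads, or opening of the allylic ketal by acidic metal hydride species.

Step 10. Most likely failures: C- instead of O-methylation; competing deprotonation next to the side-chain ketone followed by β-elimination of the lactone carboxylate; addition of the oxidofuran to the Cd ketone before it is trapped, which would also erode the enantiocontrol of step 11. Step 9 carries the related risk of acetal loss under the silyl triflate. Fallback, from 4 and 12 to 14, which bypasses steps 9 and 10: the methyl group is put on before the side chain.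
- Bromide 4 alkylates the lithium dienolate of commercial 4-methylfuran-2(5H)-one to give the ketone-free butenolide F1.
- O-Methylation of F1 (KN(SiMe3)2, MeOTf) gives the 2-methoxyfuran F2.
- Bis(enol ether) 12 is brominated at its electron-rich terminus (NBS) to the bromoketone F3.
- A photoredox radical C–H alkylation of F2 at its free 5-position with F3 (fac-Ir(ppy)3, 2,6-lutidine, blue light, high furan concentration) gives 14.

Step 15. Most likely failures: incomplete inversion at Cg because the cis-fused hemiketal is a kinetic trap; acyloin shift or retro-Claisen cleavage of the α-hydroxy dicarbonyl system if the acid has to be forced. Fallback, from 17 to 20: the oxygen at Cb is introduced last. Acid treatment of the more robust 17 removes the protecting groups, closes ring B and can be forced until Cg has equilibrated, giving the Cb-deoxy hemiketal F4. With ring B closed the Cc ketone has Cb as its only enolisable position, so persilylation (Me3SiOTf, Et3N) followed by DMDO and mild acid should give 20 by a regiospecific Rubottom oxidation.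

Step 2. Most likely failures: lateral metalation at the 6-methyl group or addition of the alkyllithium to the lactone. Fallback, from 2 to 3: electrophilic bromination of 2 at C3 (NBS) gives the 3-bromo-pyranone F5, and a Stille coupling with (tributylstannyl)methanol (Pd(PPh3)4, toluene, 100 °C) installs the hydroxymethyl group to return at 3.

## Further compounds

F1 | step 10 | 3-(ArCH2)-4-methylfuran-2(5H)-one | CC1=C(Cc2c(OCOC)c(C)c(C)oc2=O)C(=O)OC1
F2 | step 10 | 3-(ArCH2)-2-methoxy-4-methylfuran | COc1occ(C)c1Cc1c(OCOC)c(C)c(C)oc1=O
F3 | step 10 | 1-bromo-3,3-dimethyl-5-(triethylsilyloxy)hex-5-ene-2,4-dione | C=C(O[Si](CC)(CC)CC)C(=O)C(C)(C)C(=O)CBr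
F4 | step 15 | Cb-deoxy analogue of 20 (CH2 at Cb; other centres arranged as in 20) | Cc1oc(=O)c2c(c1C)O[C@]1(O)CC(=O)[C@@]3(O)C(=CC(=O)C3(C)C)[C@H](C)[C@H]1C2
F5 | step 2 | 3-bromo-4-(methoxymethoxy)-5,6-dimethyl-2H-pyran-2-one | COCOc1c(Br)c(=O)oc(C)c1C
A1 | alternative 1 | ring-B-closed methyl ketal aldehyde with pendant 2,2-dimethylcyclopentane-1,3-dione (benzoin substrate) | Cc1oc(=O)c2c(c1C)O[C@](OC)([C@H](O[Si](C)(C)C(C)(C)C)C=O)[C@H](C2)[C@@H](C)[C@H]1CC(=O)C(C)(C)C1=O
A2 | alternative 1 | tetracyclic acyloin, ring D saturated, methyl ketal at Ca, tert-butyldimethylsilyl ether at Cb | Cc1oc(=O)c2c(c1C)O[C@]1(OC)[C@H](O[Si](C)(C)C(C)(C)C)C(=O)[C@@]3(O)[C@H](CC(=O)C3(C)C)[C@H](C)[C@H]1C2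
A3 | alternative 2 | methyl ester at Ca with free ring A hydroxyl and silyloxymethyl ketone on the ring D cyclopentenone (cascade substrate) | COC(=O)[C@H](Cc1c(O)c(C)c(C)oc1=O)[C@@H](C)C1=CC(=O)C(C)(C)[C@@]1(O[Si](CC)(CC)CC)C(=O)CO[Si](C)(C)C(C)(C)C
A4 | alternative 2 | bis-silyl ether of 20 (tert-butyldimethylsilyl at Cb–O, triethylsilyl at Cd–O) | Cc1oc(=O)c2c(c1C)O[C@]1(O)[C@H](O[Si](C)(C)C(C)(C)C)C(=O)[C@@]3(O[Si](CC)(CC)CC)C(=CC(=O)C3(C)C)[C@H](C)[C@H]1C2
A5 | alternative 3 | eight-membered thialactone (S between Ca and Cb) fused to the ring D cyclopentenone | O=C1SCC(=O)[C@@]2(O[Si](CC)(CC)CC)C(=CC(=O)C2(C)C)[C@H](C)[C@H]1Cc1c(OCOC)c(C)c(C)oc1=O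
A6 | alternative 3 | ring C 1,3-diketone, the Cg epimer of 17 | O=C1CC(=O)[C@@]2(O[Si](CC)(CC)CC)C(=CC(=O)C2(C)C)[C@H](C)[C@H]1Cc1c(OCOC)c(C)c(C)oc1=O
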